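**Plan**
- Retrosynthesis: the chain C=C is removed last (H2). Ring B is then opened at O6–C5, the bond from the chain-side oxygen to the spiro carbon, which leaves ring A as a 5-substituted 2,3-dihydrofuran (enol ether C4=C5) with the C7 hydroxyl three carbons away. Next C5–C9 is cut (sp2–sp3 Suzuki–Miyaura: lactone enol phosphate + alkylborane), then the chain C=C (cross-metathesis).
- Feature used: spiro C5 is a ketone-level carbon flanked by O1 of ring A and O6 of ring B. Masked as the enol ether of ring A it turns electrophilic on protonation, so O6 can close ring B in one stereodefining event.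
- Forward order: the benzene ring is bought; the lactone ring of the phthalide is closed in step 5; ring A comes closed from (S)-γ-valerolactone and is joined in step 10; ring B is closed last in step 12; the chain alkene is then saturated.
- Stereochemistry: phthalide C3 by CBS reduction; C7 by Brown allylboration of acrolein; C2 from the chiral pool; spiro C5 by a confined chiral Brønsted acid under kinetic control.

Key step: step 12

Atom labels in the text: ring A = O1–C2(CH3)–C3–C4–C5, ring B = C5–O6–C7(chain)–C8–C9; "phthalide C3" is the lactone stereocentre. Systematic names use nomenclature locants, so the chain-bearing ring carbon is position 2 there.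
Assumption: the sense of induction of the chiral acid in step 12 cannot be predicted for this substrate and has to be settled by a test with both antipodes; the (S,S) antipode is written. The chain alkene from step 8 is drawn E; its geometry does not matter because step 13 saturates it.

Step 1
Reactants: 1 3,5-dimethoxybenzaldehyde
Product: 2 2-bromo-3,5-dimethoxybenzaldehyde
Conditions: NBS, MeCN, 0 °C → rt
Reagents that add atoms: N-bromosuccinimide, O=C1CCC(=O)N1Br
Why: Electrophilic aromatic bromination; C2 (para to one methoxy group, ortho to the other) is activated and less hindered than C4 between the two methoxy groups, so bromine enters next to the formyl group, where the lactone carbonyl will later stand.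

Step 2
Reactants: 2 2-bromo-3,5-dimethoxybenzaldehyde; 3 pent-4-enylmagnesium bromide
Product: 4 racemic 1-(2-bromo-3,5-dimethoxyphenyl)hex-5-en-1-ol
Conditions: THF, −78 → 0 °C; aq NH4Cl
Reagents that add atoms: none
Why: Grignard 1,2-addition to the aldehyde, which is much faster than bromine–magnesium exchange at low temperature; no stereocontrol is needed because the carbinol is oxidised in step 3.

Step 3
Reactants: 4 racemic 1-(2-bromo-3,5-dimethoxyphenyl)hex-5-en-1-ol
Product: 5 1-(2-bromo-3,5-dimethoxyphenyl)hex-5-en-1-one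
Conditions: Dess–Martin periodinane, CH2Cl2, rt
Reagents that add atoms: none
Why: Dess–Martin oxidation of a benzylic secondary alcohol to the aryl ketone under mild conditions that leave the terminal alkene and the aryl bromide untouched.

Step 4
Reactants: 5 1-(2-bromo-3,5-dimethoxyphenyl)hex-5-en-1-one
Product: 6 (1S)-1-(2-bromo-3,5-dimethoxyphenyl)hex-5-en-1-ol
Conditions: (R)-2-methyl-CBS-oxazaborolidine (10 mol %), catecholborane, toluene, −78 → −40 °C
Reagents that add atoms: none
Why: Corey–Bakshi–Shibata reduction; the (R)-oxazaborolidine binds the ketone with the ortho-bromoaryl group as the large substituent and delivers hydride to give the (S)-carbinol (phthalide C3), and catecholborane at low temperature does not hydroborate the terminal alkene.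

Step 5
Reactants: 6 (1S)-1-(2-bromo-3,5-dimethoxyphenyl)hex-5-en-1-ol
Product: 9 (3S)-5,7-dimethoxy-3-(pent-4-en-1-yl)-2-benzofuran-1(3H)-one, via dilithiated aryl alkoxide 7 (not isolated), via hydroxy acid 8 (not isolated)
Conditions: n-BuLi (2.2 equiv), THF, −78 °C; CO2 (g), −78 °C → rt; then 2 M HCl, rt
Reagents that add atoms: carbon dioxide, O=C=O
Why: O–H deprotonation and bromine–lithium exchange, carboxylation of the aryllithium and acid-induced lactonisation of the ortho-(hydroxyalkyl)benzoic acid close the phthalide ring without breaking the carbinol C–O bond, so phthalide C3 is retained.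

Step 6
Reactants: 10 acrolein
Product: 11 (3S)-hexa-1,5-dien-3-ol
Conditions: (−)-Ipc2B(allyl) (1 M in pentane), Et2O, −78 °C; then NaOH, H2O2, 0 °C → rt; distillation
Reagents that add atoms: (−)-B-allyldiisopinocampheylborane, C=CCB([C@H]1[C@H](C)[C@H]2C[C@@H](C1)C2(C)C)[C@H]1[C@H](C)[C@H]2C[C@@H](C1)C2(C)C
Why: Brown allylboration through a chair six-membered transition state; the reagent derived from (+)-α-pinene adds the allyl group 1,2 to the Si face of the aldehyde, which gives the (S)-dienol and sets the later C7.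

Step 7
Reactants: 11 (3S)-hexa-1,5-dien-3-ol
Product: 12 tert-butyl[(3S)-hexa-1,5-dien-3-yloxy]dimethylsilane
Conditions: TBSCl, imidazole, CH2Cl2, rt
Reagents that add atoms: tert-butyldimethylsilyl chloride, CC(C)(C)[Si](C)(C)Cl
Why: Standard silylation of a secondary alcohol; the bulky silyl ether protects the hydroxyl and shields the neighbouring vinyl group for the site-selective metathesis of step 8.

Step 8
Reactants: 9 (3S)-5,7-dimethoxy-3-(pent-4-en-1-yl)-2-benzofuran-1(3H)-one; 12 tert-butyl[(3S)-hexa-1,5-dien-3-yloxy]dimethylsilane (3 equiv)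
Product: 13 (3S)-3-[(4E,7S)-7-{[tert-butyl(dimethyl)silyl]oxy}nona-4,8-dien-1-yl]-5,7-dimethoxy-2-benzofuran-1(3H)-one
Conditions: second-generation Hoveyda–Grubbs catalyst, RuCl2(H2IMes)(=CH-C6H4-2-OiPr) (5 mol %), CH2Cl2, 40 °C
Reagents that add atoms: none
Why: Olefin cross-metathesis; the unhindered allyl terminus of 12 should react much faster than its vinyl group, which is deactivated sterically and electronically by the allylic silyloxy substituent (a known site selectivity for protected hexa-1,5-dien-3-ols), and a 1,5-diene cannot ring-close.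

Step 9
Reactants: 14 (S)-γ-valerolactone
Product: 15 (5S)-5-methyl-4,5-dihydrofuran-2-yl diphenyl phosphate
Conditions: KN(SiMe3)2, (PhO)2P(O)Cl, HMPA, THF, −78 °C (base added to lactone and chlorophosphate); used crude
Reagents that add atoms: diphenyl chlorophosphate, O=P(Cl)(Oc1ccccc1)Oc1ccccc1
Why: O-phosphorylation of the potassium lactone enolate, trapped as it forms (ketene acetal phosphate formation), turns the chiral-pool lactone into a vinyl electrophile without touching C2 of ring A.

Step 10
Reactants: 13 (3S)-3-[(4E,7S)-7-{[tert-butyl(dimethyl)silyl]oxy}nona-4,8-dien-1-yl]-5,7-dimethoxy-2-benzofuran-1(3H)-one; 15 (5S)-5-methyl-4,5-dihydrofuran-2-yl diphenyl phosphate (1.5 equiv)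
Product: 17 (3S)-3-[(4E,7R)-7-{[tert-butyl(dimethyl)silyl]oxy}-9-[(5S)-5-methyl-4,5-dihydrofuran-2-yl]non-4-en-1-yl]-5,7-dimethoxy-2-benzofuran-1(3H)-one, via B-alkyl-9-BBN adduct 16 (not isolated)
Conditions: 9-BBN (1.3 equiv), THF, 0 °C → rt; then 15, Pd(PPh3)4 (5 mol %), aq NaHCO3, DMF, 50 °C; chromatography on Et3N-deactivated silica
Reagents that add atoms: none
Why: 9-BBN hydroborates the monosubstituted vinyl group anti-Markovnikov and far faster than the 1,2-disubstituted chain alkene, and B-alkyl Suzuki–Miyaura coupling of the borane with the lactone-derived ketene acetal phosphate forms the C9–C5 sp3–sp2 bond and delivers ring A as the 2,3-dihydrofuran, while the bicarbonate base spares the phthalide (the C7 descriptor changes from S to R only through the priority rules).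

Step 11
Reactants: 17 (3S)-3-[(4E,7R)-7-{[tert-butyl(dimethyl)silyl]oxy}-9-[(5S)-5-methyl-4,5-dihydrofuran-2-yl]non-4-en-1-yl]-5,7-dimethoxy-2-benzofuran-1(3H)-one
Product: 18 (3S)-3-[(4E,7R)-7-hydroxy-9-[(5S)-5-methyl-4,5-dihydrofuran-2-yl]non-4-en-1-yl]-5,7-dimethoxy-2-benzofuran-1(3H)-one
Conditions: Bu4NF, THF, 0 °C → rt; aq NaHCO3 work-up; Et3N-deactivated silica
Reagents that add atoms: none
Why: Fluoride-induced cleavage of the silyl ether under basic conditions frees the C7 hydroxyl without touching the acid-labile enol ether or the lactone.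

Step 12
Reactants: 18 (3S)-3-[(4E,7R)-7-hydroxy-9-[(5S)-5-methyl-4,5-dihydrofuran-2-yl]non-4-en-1-yl]-5,7-dimethoxy-2-benzofuran-1(3H)-one
Product: 19 (3S)-5,7-dimethoxy-3-{(4E)-6-[(2R,5S,7S)-7-methyl-1,6-dioxaspiro[4.4]nonan-2-yl]hex-4-en-1-yl}-2-benzofuran-1(3H)-one
Conditions: (S,S)-imidodiphosphoric acid built from two (S)-3,3′-bis(2,4,6-triethylphenyl)-1,1′-bi-2-naphthol units (5 mol %), tert-butyl methyl ether, 4 Å MS, −35 °C; quench with Et3N
Reagents that add atoms: none
Why: The confined acid protonates C4 of the enol ether of ring A inside its chiral pocket while its P=O oxygen holds the C7 hydroxyl, so that O6 adds to C5 in a syn, asynchronous concerted event (or through a tight oxocarbenium–imidodiphosphate ion pair) and ring B closes. The closest known reaction type is the catalytic asymmetric spiroacetalisation of hydroxy-tethered cyclic enol ethers by confined chiral Brønsted acids, which forms small 5,5-, 5,6- and 6,6-spiroacetals under kinetic control. Ring B forms by 5-exo-trig attack of O6 on C5, the bond that is attacked (C5=O1+ or C4=C5) lying outside the new ring. The only new stereocentre, spiro C5, is set by the catalyst (reagent control), which has to place O6 on the face of ring A that carries the C2 methyl group; C2 and C7 are set earlier and are not touched. The step needs face selectivity at C5 and must stay kinetic, because the (5S) and (5R) spiroacetals are expected to be close in energy; the low temperature, the weak bulky acid and the Et3N quench are there to prevent re-ionisation of the product. In the substrate the endocyclic enol ether makes C5 the only electrophilic carbon and the three-atom tether C7–C8–C9 allows only the five-membered closure, while the isolated chain alkene and the lactone are inert to the acid.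

Step 13
Reactants: 19 (3S)-5,7-dimethoxy-3-{(4E)-6-[(2R,5S,7S)-7-methyl-1,6-dioxaspiro[4.4]nonan-2-yl]hex-4-en-1-yl}-2-benzofuran-1(3H)-one
Product: 20 (3S)-5,7-dimethoxy-3-{6-[(2S,5S,7S)-7-methyl-1,6-dioxaspiro[4.4]nonan-2-yl]hexyl}-2-benzofuran-1(3H)-one
Conditions: H2 (1 atm), PtO2, K2CO3 (trace), EtOAc, rt
Reagents that add atoms: none
Why: Heterogeneous catalytic hydrogenation of the isolated disubstituted alkene; PtO2 under slightly basic conditions should neither hydrogenolyse the benzylic lactone C–O bond nor ionise the spiroacetal, so all four stereocentres are kept (the ring-carbon descriptor changes from R to S only through the priority rules).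

**Compound list**
1 | 3,5-dimethoxybenzaldehyde | COc1cc(C=O)cc(OC)c1 | starting material
2 | 2-bromo-3,5-dimethoxybenzaldehyde | COc1cc(OC)c(Br)c(C=O)c1 | intermediate
3 | pent-4-enylmagnesium bromide | C=CCCC[Mg]Br | starting material
4 | racemic 1-(2-bromo-3,5-dimethoxyphenyl)hex-5-en-1-ol | C=CCCCC(O)c1cc(OC)cc(OC)c1Br | intermediate
5 | 1-(2-bromo-3,5-dimethoxyphenyl)hex-5-en-1-one | C=CCCCC(=O)c1cc(OC)cc(OC)c1Br | intermediate
6 | (1S)-1-(2-bromo-3,5-dimethoxyphenyl)hex-5-en-1-ol | C=CCCC[C@H](O)c1cc(OC)cc(OC)c1Br | intermediate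
7 | dilithium derivative of 6 (lithium alkoxide, 2-lithioarene) | C=CCCC[C@H](O[Li])c1cc(OC)cc(OC)c1[Li] | intermediate
8 | 2-[(1S)-1-hydroxyhex-5-en-1-yl]-4,6-dimethoxybenzoic acid | C=CCCC[C@H](O)c1cc(OC)cc(OC)c1C(=O)O | intermediate
9 | (3S)-5,7-dimethoxy-3-(pent-4-en-1-yl)-2-benzofuran-1(3H)-one | COc1cc(OC)c2c(c1)[C@H](CCCC=C)OC2=O | intermediate
10 | acrolein | C=CC=O | starting material
11 | (3S)-hexa-1,5-dien-3-ol | C=CC[C@H](O)C=C | intermediate
12 | tert-butyl[(3S)-hexa-1,5-dien-3-yloxy]dimethylsilane | C=CC[C@H](O[Si](C)(C)C(C)(C)C)C=C | intermediate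
13 | (3S)-3-[(4E,7S)-7-{[tert-butyl(dimethyl)silyl]oxy}nona-4,8-dien-1-yl]-5,7-dimethoxy-2-benzofuran-1(3H)-one | COc1cc(OC)c2c(c1)[C@H](CCC/C=C/C[C@H](O[Si](C)(C)C(C)(C)C)C=C)OC2=O | intermediate
14 | (S)-γ-valerolactone | C[C@H]1CCC(=O)O1 | starting material
15 | (5S)-5-methyl-4,5-dihydrofuran-2-yl diphenyl phosphate | C[C@H]1CC=C(OP(=O)(Oc2ccccc2)Oc2ccccc2)O1 | intermediate
16 | (3S)-3-[(4E,7R)-9-(9-borabicyclo[3.3.1]nonan-9-yl)-7-{[tert-butyl(dimethyl)silyl]oxy}non-4-en-1-yl]-5,7-dimethoxy-2-benzofuran-1(3H)-one | COc1cc(OC)c2c(c1)[C@H](CCC/C=C/C[C@H](O[Si](C)(C)C(C)(C)C)CCB1C3CCCC1CCC3)OC2=O | intermediate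
17 | (3S)-3-[(4E,7R)-7-{[tert-butyl(dimethyl)silyl]oxy}-9-[(5S)-5-methyl-4,5-dihydrofuran-2-yl]non-4-en-1-yl]-5,7-dimethoxy-2-benzofuran-1(3H)-one | COc1cc(OC)c2c(c1)[C@H](CCC/C=C/C[C@H](O[Si](C)(C)C(C)(C)C)CCC1=CC[C@H](C)O1)OC2=O | intermediate
18 | (3S)-3-[(4E,7R)-7-hydroxy-9-[(5S)-5-methyl-4,5-dihydrofuran-2-yl]non-4-en-1-yl]-5,7-dimethoxy-2-benzofuran-1(3H)-one | COc1cc(OC)c2c(c1)[C@H](CCC/C=C/C[C@H](O)CCC1=CC[C@H](C)O1)OC2=O | intermediate
19 | (3S)-5,7-dimethoxy-3-{(4E)-6-[(2R,5S,7S)-7-methyl-1,6-dioxaspiro[4.4]nonan-2-yl]hex-4-en-1-yl}-2-benzofuran-1(3H)-one | COc1cc(OC)c2c(c1)[C@H](CCC/C=C/C[C@H]1CC[C@]3(CC[C@H](C)O3)O1)OC2=O | intermediate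
20 | (3S)-5,7-dimethoxy-3-{6-[(2S,5S,7S)-7-methyl-1,6-dioxaspiro[4.4]nonan-2-yl]hexyl}-2-benzofuran-1(3H)-one | COc1cc(OC)c2c(c1)[C@H](CCCCCC[C@H]1CC[C@]3(CC[C@H](C)O3)O1)OC2=O | target

**Totals**
Total step count: 13. Longest linear sequence: 10 steps (steps 1–5, 8, 10–13).

**Steps most likely to fail**

Step 12. The process at risk is low facial discrimination at C5 during ring closure, or acid-induced re-ionisation that lets the spiro centre drift to the equilibrium mixture. The fallback sets out from 18 and comes back at 19, and gives up kinetic control. Compound 18 is cyclised with pyridinium p-toluenesulfonate in CH2Cl2 at rt under thermodynamic control. Compound 19 is separated by preparative HPLC from its spiro epimer (3S)-5,7-dimethoxy-3-{(4E)-6-[(2R,5R,7S)-7-methyl-1,6-dioxaspiro[4.4]nonan-2-yl]hex-4-en-1-yl}-2-benzofuran-1(3H)-one F1. F1 is returned to the same acid for re-equilibration and renewed separation, so that the material is funnelled into 19.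

Step 10. The process at risk is hydrolysis of the five-membered ketene acetal phosphate under the aqueous base before oxidative addition, or slow transmetalation of the β-branched alkylborane. The fallback sets out from 13 and comes back at 17, and builds the enol ether by alkynol cycloisomerisation instead.
- 9-BBN and then NaBO3 should give the primary alcohol (3S)-3-[(4E,7S)-7-{[tert-butyl(dimethyl)silyl]oxy}-9-hydroxynon-4-en-1-yl]-5,7-dimethoxy-2-benzofuran-1(3H)-one F2.
- I2, PPh3 and imidazole should give the iodide (3S)-3-[(4E,7S)-7-{[tert-butyl(dimethyl)silyl]oxy}-9-iodonon-4-en-1-yl]-5,7-dimethoxy-2-benzofuran-1(3H)-one F3.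
- Alkyl Sonogashira coupling of F3 with commercial (S)-pent-4-yn-2-ol (C#CC[C@H](C)O) under [(η3-C3H5)PdCl]2, 1,3-bis(1-adamantyl)imidazolium chloride, CuI, Cs2CO3, DMF/Et2O, 45 °C should give the homopropargylic alcohol (3S)-3-[(4E,7R,13S)-7-{[tert-butyl(dimethyl)silyl]oxy}-13-hydroxytetradec-4-en-10-yn-1-yl]-5,7-dimethoxy-2-benzofuran-1(3H)-one F4.
- PdCl2(MeCN)2 in dry THF then closes ring A by 5-endo-dig hydroalkoxylation to give 17.

Step 8. The process at risk is loss of site selectivity, that is metathesis at the silyloxy-substituted vinyl group or at both alkenes of 12. The fallback sets out from 9 and comes back at 13, and masks that vinyl group as a silylalkyne.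
- Commercial 3-(trimethylsilyl)propynal (C[Si](C)(C)C#CC=O) is allylated as in step 6 to (3S)-1-(trimethylsilyl)hex-5-en-1-yn-3-ol F5.
- F5 is silylated as in step 7 to its tert-butyldimethylsilyl ether F6.
- Cross-metathesis of 9 with F6, which has a single alkene, under the conditions of step 8 should give (3S)-3-[(4E,7S)-7-{[tert-butyl(dimethyl)silyl]oxy}-9-(trimethylsilyl)non-4-en-8-yn-1-yl]-5,7-dimethoxy-2-benzofuran-1(3H)-one F7.
- K2CO3 in MeOH removes the C-silyl group to give the terminal alkyne (3S)-3-[(4E,7S)-7-{[tert-butyl(dimethyl)silyl]oxy}non-4-en-8-yn-1-yl]-5,7-dimethoxy-2-benzofuran-1(3H)-one F8.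
- Semihydrogenation (H2, Pd/CaCO3 poisoned with Pb(OAc)2, quinoline, EtOAc) gives 13.

**Further compounds**
F1 | step 12 | (3S)-5,7-dimethoxy-3-{(4E)-6-[(2R,5R,7S)-7-methyl-1,6-dioxaspiro[4.4]nonan-2-yl]hex-4-en-1-yl}-2-benzofuran-1(3H)-one | COc1cc(OC)c2c(c1)[C@H](CCC/C=C/C[C@H]1CC[C@@]3(CC[C@H](C)O3)O1)OC2=O
F2 | step 10 | (3S)-3-[(4E,7S)-7-{[tert-butyl(dimethyl)silyl]oxy}-9-hydroxynon-4-en-1-yl]-5,7-dimethoxy-2-benzofuran-1(3H)-one | COc1cc(OC)c2c(c1)[C@H](CCC/C=C/C[C@H](O[Si](C)(C)C(C)(C)C)CCO)OC2=O
F3 | step 10 | (3S)-3-[(4E,7S)-7-{[tert-butyl(dimethyl)silyl]oxy}-9-iodonon-4-en-1-yl]-5,7-dimethoxy-2-benzofuran-1(3H)-one | COc1cc(OC)c2c(c1)[C@H](CCC/C=C/C[C@H](O[Si](C)(C)C(C)(C)C)CCI)OC2=O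
F4 | step 10 | (3S)-3-[(4E,7R,13S)-7-{[tert-butyl(dimethyl)silyl]oxy}-13-hydroxytetradec-4-en-10-yn-1-yl]-5,7-dimethoxy-2-benzofuran-1(3H)-one | COc1cc(OC)c2c(c1)[C@H](CCC/C=C/C[C@H](O[Si](C)(C)C(C)(C)C)CCC#CC[C@H](C)O)OC2=O
F5 | step 8 | (3S)-1-(trimethylsilyl)hex-5-en-1-yn-3-ol | C=CC[C@H](O)C#C[Si](C)(C)C
F6 | step 8 | tert-butyl(dimethyl){[(3S)-1-(trimethylsilyl)hex-5-en-1-yn-3-yl]oxy}silane | C=CC[C@H](O[Si](C)(C)C(C)(C)C)C#C[Si](C)(C)C
F7 | step 8 | (3S)-3-[(4E,7S)-7-{[tert-butyl(dimethyl)silyl]oxy}-9-(trimethylsilyl)non-4-en-8-yn-1-yl]-5,7-dimethoxy-2-benzofuran-1(3H)-one | COc1cc(OC)c2c(c1)[C@H](CCC/C=C/C[C@H](O[Si](C)(C)C(C)(C)C)C#C[Si](C)(C)C)OC2=O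
F8 | step 8 | (3S)-3-[(4E,7S)-7-{[tert-butyl(dimethyl)silyl]oxy}non-4-en-8-yn-1-yl]-5,7-dimethoxy-2-benzofuran-1(3H)-one | COc1cc(OC)c2c(c1)[C@H](CCC/C=C/C[C@H](O[Si](C)(C)C(C)(C)C)C#C)OC2=O
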